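**Retrosynthetic overview**
1. Target ⇐ acetylation of the C1 hydroxyl ⇐ cis-1,10-diol ⇐ OsO4 dihydroxylation of a Z-C1=C10 alkene in an 11-oxabicyclo[6.2.1]undec-3-ene.
2. Medium ring (formed second) ⇐ ring-closing metathesis across a cis-2,5-disubstituted oxolane that carries a prenyl-terminated chain and a methallyl group.
3. Oxolane (formed first, key step) ⇐ C5–O8 bond by 5-exo opening of a Sharpless epoxide by the C8 oxygen, triggered in the same flask by a SmI2-catalysed Evans–Tishchenko reduction with cinnamaldehyde, which also sets C8 and installs the cinnamate.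
4. Acyclic β-hydroxy ketone ⇐ reductive aldol (C6–C7) between the epoxy aldehyde from geraniol and 2,6-dimethylhepta-1,5-dien-4-one (from 3-methylbut-2-enoyl chloride and methallylsilane).

Numbering used for all intermediates: C1–C10 are the carbons of the ten-membered carbocycle of the target (C1 = CH–OAc, C4 = C(CH3)OH, C5 and C8 = ether carbons, C6 = CH–O-cinnamoyl, C7 = CH–iPr, C10 = C(CH3)OH). None of these steps has been run; selectivities are predictions.

**Route**

Step 1
Reactants: 1 geraniol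
Product: 2 [(2R,3R)-3-methyl-3-(4-methylpent-3-en-1-yl)oxiran-2-yl]methanol
Conditions: Ti(OiPr)4 (5 mol%), D-(−)-diethyl tartrate (6 mol%), t-BuOOH, 4 Å MS, CH2Cl2, −20 °C
Reagents that add atoms: tert-butyl hydroperoxide CC(C)(C)OO
Why: Sharpless asymmetric epoxidation of the allylic alcohol, in which the Ti(OiPr)4/D-tartrate complex delivers oxygen to the face that gives the (2R,3R)-epoxide, setting C4 and the C5 centre that is inverted later, while the remote trisubstituted alkene is untouched.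

Step 2
Reactants: 2 [(2R,3R)-3-methyl-3-(4-methylpent-3-en-1-yl)oxiran-2-yl]methanol
Product: 3 (2S,3R)-3-methyl-3-(4-methylpent-3-en-1-yl)oxirane-2-carbaldehyde
Conditions: TEMPO (10 mol%), PhI(OAc)2 (1.1 equiv), CH2Cl2, 23 °C
Reagents that add atoms: none
Why: Oxoammonium (TEMPO) oxidation of the primary alcohol stops at the aldehyde under near-neutral conditions, so the epoxide and both stereocentres survive (the descriptor at C2 changes only because of CIP priorities).

Step 3
Reactants: 4 3-methylbut-2-enoyl chloride; 5 trimethyl(2-methylprop-2-en-1-yl)silane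
Product: 6 2,6-dimethylhepta-1,5-dien-4-one
Conditions: AlCl3 (1.05 equiv), CH2Cl2, −78 °C, 30 min; cold aqueous NaHCO3
Reagents that add atoms: none
Why: Lewis acid-mediated acylation of an allylsilane (Hosomi–Sakurai-type SE2' acylation), in which the acyl chloride–AlCl3 complex attacks the CH2 terminus and loss of the silyl group gives the β,γ-unsaturated ketone, the low temperature preventing conjugation of the new alkene.

Step 4
Reactants: 6 2,6-dimethylhepta-1,5-dien-4-one; 3 (2S,3R)-3-methyl-3-(4-methylpent-3-en-1-yl)oxirane-2-carbaldehyde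
Product: 9 (5R,6R)-6-hydroxy-2-methyl-6-[(2R,3R)-3-methyl-3-(4-methylpent-3-en-1-yl)oxiran-2-yl]-5-(propan-2-yl)hex-1-en-4-one, via catecholboron enolate 7 (not isolated), via boron aldolate 8 (not isolated)
Conditions: 6 (1.2 equiv), catecholborane (1.15 equiv), THF, 23 °C, 4 h; then 3, −78 → −20 °C; aqueous NaHCO3/MeOH
Reagents that add atoms: none
Why: Borane-mediated reductive aldol, in which catecholborane adds hydride 1,4 to the s-cis β,β-dimethyl enone through a six-membered transition state to give only the Z-boron enolate, which adds to the aldehyde through a closed Zimmerman–Traxler transition state (C6–OH and C7–iPr syn) on the Felkin–Anh/Cornforth face of the α-epoxy aldehyde (new C6–O anti to the epoxide C5–O), so both new centres are set from the Sharpless epoxide.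

Step 5
Reactants: 9 (5R,6R)-6-hydroxy-2-methyl-6-[(2R,3R)-3-methyl-3-(4-methylpent-3-en-1-yl)oxiran-2-yl]-5-(propan-2-yl)hex-1-en-4-one; 10 (2E)-3-phenylprop-2-enal
Product: 13 (2S,3R,4S,5S)-2-[(2R)-2-hydroxy-6-methylhept-5-en-2-yl]-5-(2-methylprop-2-en-1-yl)-4-(propan-2-yl)oxolan-3-yl (2E)-3-phenylprop-2-enoate, via samarium hemiacetal 11 (not isolated), via hydroxy cinnamate 12 (not isolated)
Conditions: 10 (4 equiv), SmI2 (30 mol%), THF, −10 °C, 3 h; then 40 °C, 12 h; aqueous NaHCO3
Reagents that add atoms: none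
Why: Proposed new method: an Evans–Tishchenko reduction terminated by etherification — trivalent samarium binds the hemiacetal formed from the C6 hydroxyl and the enal together with the C8 ketone, intramolecular hydride transfer through a chair-like six-membered transition state gives the C8 samarium alkoxide anti to O6 (sets 8S) and leaves O6 as the cinnamate, and this metal alkoxide, sitting 1,4 to C5, opens the samarium-activated epoxide by 5-exo-tet SN2 attack at the secondary carbon with inversion (5R → 5S), closing the oxolane and freeing the C4 tertiary alcohol; the closest known reactions are the SmI2-catalysed Evans–Tishchenko reduction of β-hydroxy ketones and the acid- or lanthanide-promoted 5-exo cyclisation of 4,5-epoxy alcohols, which have not been coupled in one operation or run with an enal as hydride and acyl donor.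

Step 6
Reactants: 13 (2S,3R,4S,5S)-2-[(2R)-2-hydroxy-6-methylhept-5-en-2-yl]-5-(2-methylprop-2-en-1-yl)-4-(propan-2-yl)oxolan-3-yl (2E)-3-phenylprop-2-enoate
Product: 14 (1S,3Z,7R,8S,9R,10S)-7-hydroxy-3,7-dimethyl-10-(propan-2-yl)-11-oxabicyclo[6.2.1]undec-3-en-9-yl (2E)-3-phenylprop-2-enoate
Conditions: second-generation Hoveyda–Grubbs catalyst (10 mol%, two portions), toluene (2 mM), 80 °C, argon sparge
Reagents that add atoms: none
Why: Ring-closing olefin metathesis, in which the catalyst loads at the prenyl terminus (loss of 2-methylpropene) and closes onto the 1,1-disubstituted alkene across the cis-2,5-disubstituted oxolane that holds both chains on one face, the nine-membered oxacycle accepting only the Z-trisubstituted alkene and the electron-poor cinnamate alkene staying out of the reaction.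

Step 7
Reactants: 14 (1S,3Z,7R,8S,9R,10S)-7-hydroxy-3,7-dimethyl-10-(propan-2-yl)-11-oxabicyclo[6.2.1]undec-3-en-9-yl (2E)-3-phenylprop-2-enoate
Product: 15 (1S,3R,4S,7R,8S,9R,10S)-3,4,7-trihydroxy-3,7-dimethyl-10-(propan-2-yl)-11-oxabicyclo[6.2.1]undecan-9-yl (2E)-3-phenylprop-2-enoate
Conditions: OsO4 (2 mol%), NMO (1.2 equiv), acetone/H2O (8:1), 0 °C
Reagents that add atoms: 4-methylmorpholine N-oxide C[N+]1([O-])CCOCC1; water O
Why: Upjohn dihydroxylation, in which OsO4 reacts with the electron-rich trisubstituted ring alkene much faster than with the conjugated cinnamate and the suprafacial [3+2] addition to the Z-alkene comes from the ring face turned away from the C6–C7 bridge, giving the cis-(1S,10R)-diol.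

Step 8
Reactants: 15 (1S,3R,4S,7R,8S,9R,10S)-3,4,7-trihydroxy-3,7-dimethyl-10-(propan-2-yl)-11-oxabicyclo[6.2.1]undecan-9-yl (2E)-3-phenylprop-2-enoate
Product: 16 (1S,3R,4S,7R,8S,9R,10S)-4-(acetyloxy)-3,7-dihydroxy-3,7-dimethyl-10-(propan-2-yl)-11-oxabicyclo[6.2.1]undecan-9-yl (2E)-3-phenylprop-2-enoate
Conditions: Ac2O (1.5 equiv), pyridine, DMAP (5 mol%), CH2Cl2, 0 → 23 °C
Reagents that add atoms: acetic anhydride CC(=O)OC(C)=O
Why: DMAP-catalysed acylation takes the only secondary hydroxyl (C1), since the two tertiary hydroxyls at C4 and C10 do not acylate under these conditions, and no stereocentre is touched.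

**Compound list**
1 | geraniol, (2E)-3,7-dimethylocta-2,6-dien-1-ol | CC(C)=CCC/C(C)=C/CO | starting material
2 | [(2R,3R)-3-methyl-3-(4-methylpent-3-en-1-yl)oxiran-2-yl]methanol | CC(C)=CCC[C@@]1(C)O[C@@H]1CO | intermediate
3 | (2S,3R)-3-methyl-3-(4-methylpent-3-en-1-yl)oxirane-2-carbaldehyde | CC(C)=CCC[C@@]1(C)O[C@@H]1C=O | intermediate
4 | 3-methylbut-2-enoyl chloride | CC(C)=CC(=O)Cl | starting material
5 | trimethyl(2-methylprop-2-en-1-yl)silane | C=C(C)C[Si](C)(C)C | starting material
6 | 2,6-dimethylhepta-1,5-dien-4-one | CC(C)=CC(=O)CC(C)=C | intermediate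
7 | 2-{[(4Z)-2,6-dimethylhepta-1,4-dien-4-yl]oxy}-1,3,2-benzodioxaborole (catecholboron enolate) | CC(C)/C=C(/CC(C)=C)OB1Oc2ccccc2O1 | intermediate (not isolated)
8 | O6-(1,3,2-benzodioxaborol-2-yl) ester of 9 (boron aldolate) | CC(C)=CCC[C@@]1(C)O[C@@H]1[C@H](OB2Oc3ccccc3O2)[C@@H](C(C)C)C(=O)CC(C)=C | intermediate (not isolated)
9 | (5R,6R)-6-hydroxy-2-methyl-6-[(2R,3R)-3-methyl-3-(4-methylpent-3-en-1-yl)oxiran-2-yl]-5-(propan-2-yl)hex-1-en-4-one | CC(C)=CCC[C@@]1(C)O[C@@H]1[C@H](O)[C@@H](C(C)C)C(=O)CC(C)=C | intermediate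
10 | (2E)-3-phenylprop-2-enal (cinnamaldehyde) | O=C/C=C/c1ccccc1 | starting material
11 | hemiacetal of the C6 hydroxyl of 9 with 10, samarium-bound, hemiacetal carbon undefined | CC(C)=CCC[C@@]1(C)O[C@@H]1[C@H](OC(O)/C=C/c2ccccc2)[C@@H](C(C)C)C(=O)CC(C)=C | intermediate (not isolated)
12 | (1R,2S,3S)-3-hydroxy-5-methyl-1-[(2R,3R)-3-methyl-3-(4-methylpent-3-en-1-yl)oxiran-2-yl]-2-(propan-2-yl)hex-5-en-1-yl (2E)-3-phenylprop-2-enoate | CC(C)=CCC[C@@]1(C)O[C@@H]1[C@H](OC(=O)/C=C/c2ccccc2)[C@@H](C(C)C)[C@@H](O)CC(C)=C | intermediate (not isolated)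
13 | (2S,3R,4S,5S)-2-[(2R)-2-hydroxy-6-methylhept-5-en-2-yl]-5-(2-methylprop-2-en-1-yl)-4-(propan-2-yl)oxolan-3-yl (2E)-3-phenylprop-2-enoate | CC(C)=CCC[C@@](C)(O)[C@H]1O[C@@H](CC(C)=C)[C@H](C(C)C)[C@H]1OC(=O)/C=C/c2ccccc2 | intermediate
14 | (1S,3Z,7R,8S,9R,10S)-7-hydroxy-3,7-dimethyl-10-(propan-2-yl)-11-oxabicyclo[6.2.1]undec-3-en-9-yl (2E)-3-phenylprop-2-enoate | C/C1=C/CC[C@@](C)(O)[C@H]2O[C@@H](C1)[C@H](C(C)C)[C@H]2OC(=O)/C=C/c3ccccc3 | intermediate
15 | (1S,3R,4S,7R,8S,9R,10S)-3,4,7-trihydroxy-3,7-dimethyl-10-(propan-2-yl)-11-oxabicyclo[6.2.1]undecan-9-yl (2E)-3-phenylprop-2-enoate | O[C@H]1CC[C@@](C)(O)[C@H]2O[C@@H](C[C@@]1(C)O)[C@H](C(C)C)[C@H]2OC(=O)/C=C/c3ccccc3 | intermediate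
16 | (1S,3R,4S,7R,8S,9R,10S)-4-(acetyloxy)-3,7-dihydroxy-3,7-dimethyl-10-(propan-2-yl)-11-oxabicyclo[6.2.1]undecan-9-yl (2E)-3-phenylprop-2-enoate | CC(=O)O[C@H]1CC[C@@](C)(O)[C@H]2O[C@@H](C[C@@]1(C)O)[C@H](C(C)C)[C@H]2OC(=O)/C=C/c1ccccc1 | target

**Step count**
Total: 8 steps. Longest linear sequence: 7 steps (steps 1, 2, 4, 5, 6, 7, 8 from geraniol).

**Three steps most likely to fail, each with one fallback**

Step 4 (reductive aldol). The 1,4-hydroboration of a β,β-disubstituted enone may be slow, and the facial selectivity rests only on the α-epoxy aldehyde. The fallback uses an auxiliary-controlled aldol. It sets out from 3. (R)-4-Benzyloxazolidin-2-one is acylated (n-BuLi, 3-methylbutanoyl chloride) to the acyl oxazolidinone F1. Its dibutylboron Z-enolate (Bu2BOTf, i-Pr2NEt, CH2Cl2, −78 °C) adds to 3 to give the Evans syn aldol imide F2. Transamidation (MeNHOMe·HCl, AlMe3, −20 °C) gives the Weinreb amide F3. 2-Methylallylmagnesium chloride (THF, −78 °C) then gives the ketone, and the route is rejoined at 9.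

Step 5 (the proposed Tishchenko–etherification). The enal may be a poor hydride donor, the hydroxy ester 12 may not cyclise in the flask, or it may cyclise at C4 or suffer acyl migration. The fallback is three known steps and sets out from 9. Me4NBH(OAc)3 (MeCN/AcOH, −20 °C) gives the 1,3-anti diol F4 by hydroxyl-directed hydride delivery. NaH (THF, 0 °C) closes the ring by alkoxide 5-exo opening of the epoxide at C5 to the oxolane diol F5. Cinnamoyl chloride (pyridine, DMAP, CH2Cl2) acylates its only secondary hydroxyl, and the route is rejoined at 13.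

Step 6 (ring-closing metathesis). Both alkenes are hindered (one trisubstituted, one 1,1-disubstituted) and a medium ring is formed. The fallback is a relay through a terminal alkene and sets out from 13. Ethenolysis (ethylene 1 atm, second-generation Hoveyda–Grubbs catalyst, CH2Cl2, 23 °C) trims the prenyl terminus to give the vinyl compound F6. Ring closure of this monosubstituted/1,1-disubstituted diene (second-generation Grubbs catalyst, toluene, 80 °C, high dilution) rejoins the route at 14.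

Further compounds
F1 | step 4 | (4R)-4-benzyl-3-(3-methylbutanoyl)-1,3-oxazolidin-2-one | CC(C)CC(=O)N1[C@H](Cc2ccccc2)COC1=O
F2 | step 4 | (4R)-4-benzyl-3-{(2R,3R)-3-hydroxy-3-[(2R,3R)-3-methyl-3-(4-methylpent-3-en-1-yl)oxiran-2-yl]-2-(propan-2-yl)propanoyl}-1,3-oxazolidin-2-one | CC(C)=CCC[C@@]1(C)O[C@@H]1[C@H](O)[C@@H](C(C)C)C(=O)N2[C@H](Cc3ccccc3)COC2=O
F3 | step 4 | (2R,3R)-3-hydroxy-N-methoxy-N-methyl-3-[(2R,3R)-3-methyl-3-(4-methylpent-3-en-1-yl)oxiran-2-yl]-2-(propan-2-yl)propanamide | CC(C)=CCC[C@@]1(C)O[C@@H]1[C@H](O)[C@@H](C(C)C)C(=O)N(C)OC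
F4 | step 5 | (1R,2S,3S)-5-methyl-1-[(2R,3R)-3-methyl-3-(4-methylpent-3-en-1-yl)oxiran-2-yl]-2-(propan-2-yl)hex-5-ene-1,3-diol | CC(C)=CCC[C@@]1(C)O[C@@H]1[C@H](O)[C@@H](C(C)C)[C@@H](O)CC(C)=C
F5 | step 5 | (2S,3R,4R,5S)-2-[(2R)-2-hydroxy-6-methylhept-5-en-2-yl]-5-(2-methylprop-2-en-1-yl)-4-(propan-2-yl)oxolan-3-ol | CC(C)=CCC[C@@](C)(O)[C@H]1O[C@@H](CC(C)=C)[C@H](C(C)C)[C@H]1O
F6 | step 6 | (2S,3R,4S,5S)-2-[(2R)-2-hydroxyhex-5-en-2-yl]-5-(2-methylprop-2-en-1-yl)-4-(propan-2-yl)oxolan-3-yl (2E)-3-phenylprop-2-enoate | C=CCC[C@@](C)(O)[C@H]1O[C@@H](CC(C)=C)[C@H](C(C)C)[C@H]1OC(=O)/C=C/c2ccccc2
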